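**Retrosynthetic overview**

1. The target comes from alcohol 24 by angeloylation at O19 and release of the C15 acid from its tert-butyl ester. The 7-ene and H-9α of 23 come from a 1,4-hydrogenation of the ring B 6,8-diene 22, whose C9–C11 bond is a Negishi coupling of dienyl triflate 17 with the (Z)-enoate zinc reagent 21.
2. 17 is reached from the trans-decalin 7,9-dione 13 (ring B as a 2-methylcyclohexane-1,3-dione). 13 is cut at C5–C10 (Michael) and C7–C8 (Claisen) in one operation back to the monocyclic keto δ-lactone 10.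
3. Enabling feature: ring B consists of two three-carbon halves, C5–C6–C7 and C8–C9–C10, joined only by the C5–C10 and C7–C8 bonds, so with carbonyls at C7 and C9 it is the retron of a [3+3] Michael–Claisen annulation. The axial C19 oxygen on quaternary C4 can reach C7 as a δ-lactone ring (O–C19–C4–C5=C6–C7) that activates C5, relays the C4 configuration to C5, acts as the acyl donor and is opened to the free 19-OH in the same step.
4. 10 comes from geraniol: Sharpless epoxidation and an epoxy silyl ether rearrangement set quaternary C4, Z-olefination and lactonisation build the temporary ring, and SeO2 oxidation, Et2Zn addition and redox isomerisation turn the prenyl end into the ethyl ketone.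
5. Order of ring formation: temporary lactone ring (step 5), then ring A (C5–C10) and ring B (C7–C8) together in step 9, which also destroys the lactone ring.

Key step: step 9

Remarks on the chemistry:
- Labdane numbering (C1–C20) is used in the text for the atoms of all intermediates.
- Assumption: the rearrangement of step 3 proceeds with anti migration of the siloxymethyl group (inversion at the tertiary epoxide carbon). This makes the D-tartrate-derived (2R,3R)-epoxide the correct one; with syn migration L-tartrate would be used instead.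
- Angelic anhydride and 4-bromobut-1-yne are taken as commercial. Compounds 9 and 10 are epimer mixtures at centres that are destroyed in steps 8 and 9.

**Route**

Step 1
Reactants: 1 geraniol
Product: 2 (2R,3R)-2,3-epoxygeraniol
Conditions: Ti(OiPr)4 (5 mol %), D-(−)-diethyl tartrate (6 mol %), t-BuOOH, 4 Å sieves, CH2Cl2, −20 °C
Reagents that add atoms: tert-butyl hydroperoxide, CC(C)(C)OO
Why: Sharpless asymmetric epoxidation; the D-tartrate titanium catalyst should deliver oxygen to the face of the allylic alcohol that gives the (2R,3R)-epoxide, and the distal trisubstituted alkene is not an allylic alcohol and stays.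

Step 2
Reactants: 2 (2R,3R)-2,3-epoxygeraniol
Product: 3 tert-butyldimethylsilyl ether of 2
Conditions: TBSCl, imidazole, DMF, 0 °C to rt
Reagents that add atoms: tert-butyldimethylsilyl chloride, CC(C)(C)[Si](C)(C)Cl
Why: standard silylation of the primary alcohol, needed because the rearrangement of step 3 requires the silyl ether.

Step 3
Reactants: 3 epoxy silyl ether
Product: 4 (R)-2-{[(tert-butyldimethylsilyl)oxy]methyl}-2,6-dimethylhept-5-enal
Conditions: MeAl(OAr)2 (Ar = 4-bromo-2,6-di-tert-butylphenyl; MABR, 2 equiv, from Me3Al and ArOH), CH2Cl2, −78 °C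
Reagents that add atoms: none
Why: Lewis acid-promoted epoxy silyl ether rearrangement (semipinacol type); the bulky aluminium reagent opens the epoxide at the tertiary carbon and the siloxymethyl group migrates anti to the leaving oxygen, so the epoxide chirality is transferred with inversion to the new quaternary carbon C4.

Step 4
Reactants: 4 (R)-aldehyde
Product: 5 methyl (2Z,4S)-4-{[(tert-butyldimethylsilyl)oxy]methyl}-4,8-dimethylnona-2,7-dienoate
Conditions: (CF3CH2O)2P(O)CH2CO2Me, KN(SiMe3)2, 18-crown-6, THF, −78 °C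
Reagents that add atoms: methyl bis(2,2,2-trifluoroethyl)phosphonoacetate, COC(=O)CP(=O)(OCC(F)(F)F)OCC(F)(F)F
Why: Still–Gennari olefination should give the Z-enoate needed for lactonisation; the aldehyde has no α-hydrogen and cannot epimerise.

Step 5
Reactants: 5 Z-enoate
Product: 7 (5S)-5-methyl-5-(4-methylpent-3-en-1-yl)-5,6-dihydro-2H-pyran-2-one, via hydroxy ester 6 (not isolated)
Conditions: HF·pyridine, THF, 0 °C to rt; then PPTS (cat.), benzene, 50 °C
Reagents that add atoms: none
Why: desilylation frees the δ-hydroxy Z-enoate, which should lactonise readily because of the Z geometry and the gem-disubstituted C4.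

Step 6
Reactants: 7 unsaturated δ-lactone
Product: 8 (2E)-2-methyl-6-[(3S)-3-methyl-6-oxo-3,6-dihydro-2H-pyran-3-yl]hex-2-enal
Conditions: SeO2 (1.2 equiv), 1,4-dioxane/H2O, 80 °C
Reagents that add atoms: selenium dioxide, O=[Se]=O
Why: Riley allylic oxidation (ene reaction, then [2,3]-shift) at the E-methyl of the trisubstituted alkene, carried through to the enal; the lactone alkene is electron-poor and has no allylic hydrogen.

Step 7
Reactants: 8 enal
Product: 9 (5S)-5-[(3E)-5-hydroxy-4-methylhept-3-en-1-yl]-5-methyl-5,6-dihydro-2H-pyran-2-one (both carbinol epimers)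
Conditions: Et2Zn (1.5 equiv), 2-(dibutylamino)ethanol (10 mol %), toluene, 0 °C to rt
Reagents that add atoms: diethylzinc, CC[Zn]CC
Why: amino alcohol-accelerated 1,2-addition of a dialkylzinc to the aldehyde, to which the lactone is inert; the new carbinol centre is removed in step 8.

Step 8
Reactants: 9 allylic alcohol
Product: 10 (5S)-5-methyl-5-(4-methyl-5-oxoheptyl)-5,6-dihydro-2H-pyran-2-one (both epimers at the chain methine, the later C10)
Conditions: RuCl2(PPh3)3 (5 mol %), toluene, 110 °C
Reagents that add atoms: none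
Why: ruthenium hydride-catalysed redox isomerisation of a secondary allylic alcohol to the saturated ketone; the lactone alkene cannot migrate because C4 is quaternary.

Step 9
Reactants: 10 keto δ-lactone
Product: 13 (4aS,5S,8aS)-5-(hydroxymethyl)-2,5,8a-trimethylhexahydronaphthalene-1,3(2H,4H)-dione (trans-decalin, H-5α, CH3-10β, 4β-CH2OH; mainly enolised), via Michael adduct 11 (not isolated), via hydroxy methyl ester 12 (not isolated)
Conditions: NaOMe (3 equiv), MeOH (0.02 M), 65 °C; then aq. HCl to pH 3
Reagents that add atoms: none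
Why: Methoxide equilibrates the ketone enolates, the tetrasubstituted C10 enolate adds to C5 of the unsaturated δ-lactone (Michael, gives 11), methoxide opens the now saturated lactone to hydroxy ester 12, and the C8 enolate acylates at C7 (Dieckmann-type Claisen), the 1,3-dione enolate being the thermodynamic sink. The closest known reaction type is the consecutive Michael–Claisen [3+3] synthesis of cyclohexane-1,3-diones from ketones and α,β-unsaturated esters (dimedone synthesis), here intramolecular. Ring A closes by a 6-(enolexo)-exo-trig Michael addition and ring B by a 6-(enolexo)-exo-trig acyl substitution. C5 is set by the lactone ring: axial attack on the cyclic enoate by the chain held on C4 can only give the cis-fused bicycle, so C19 and C6 end cis and H-5 is α; C10 is set in the chair-like transition state of ring A, where the planar enolate carbon C9 sits anti to quaternary C4 and the small methyl takes the crowded sector between C4 and C6, which gives the trans relation of H-5 and CH3-10. The step needs regioselectivity between the C8 and C10 enolates, secured by ring size (C10 reaches C5 through a six-membered ring, C8 would close an eight-membered one), and C-acylation at C7, secured because after the Michael addition C8 is the only enolisable carbon placed 1,5 to the ester carbon.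

Step 10
Reactants: 13 dione alcohol
Product: 14 (4aS,5S,8aS)-5-{[(tert-butyldimethylsilyl)oxy]methyl}-2,5,8a-trimethylhexahydronaphthalene-1,3(2H,4H)-dione
Conditions: TBSCl, imidazole, DMF, 40 °C; dilute citric acid work-up
Reagents that add atoms: tert-butyldimethylsilyl chloride, CC(C)(C)[Si](C)(C)Cl
Why: silylation of the primary 19-OH; any O-silyl enol ether of the dione should be cleaved by the mildly acidic work-up.

Step 11
Reactants: 14 silyl-protected dione
Product: 15 (4aS,5S,8aS)-5-{[(tert-butyldimethylsilyl)oxy]methyl}-2,5,8a-trimethyl-1-oxo-1,4,4a,5,6,7,8,8a-octahydronaphthalen-3-yl triflate (triflate on C7, ketone on C9)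
Conditions: Tf2O (1.1 equiv), pyridine, CH2Cl2, −78 to 0 °C
Reagents that add atoms: trifluoromethanesulfonic anhydride, O=S(=O)(OS(=O)(=O)C(F)(F)F)C(F)(F)F
Why: O-sulfonylation of the enolised 1,3-dione; the oxygen on C7 should react because the oxygen on C9 is shielded by quaternary C10.

Step 12
Reactants: 15 vinylogous acyl triflate
Product: 16 (4aS,5S,8aS)-5-{[(tert-butyldimethylsilyl)oxy]methyl}-2,5,8a-trimethyl-4a,5,6,7,8,8a-hexahydronaphthalen-1(4H)-one (9-oxo-7-ene)
Conditions: Pd(OAc)2 (5 mol %), PPh3 (10 mol %), HCO2H, Bu3N, DMF, 60 °C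
Reagents that add atoms: none
Why: palladium-catalysed formate reduction of an enol triflate (oxidative addition, formate exchange, decarboxylation, reductive elimination) replaces the triflate on C7 by hydrogen and leaves the enone.

Step 13
Reactants: 16 enone
Product: 17 (4aS,5S,8aS)-5-{[(tert-butyldimethylsilyl)oxy]methyl}-2,5,8a-trimethyl-4a,5,6,7,8,8a-hexahydronaphthalen-1-yl triflate (6,8-diene, triflate on C9)
Conditions: LiN(iPr)2 (1.2 equiv), THF, −78 °C; PhNTf2, −78 to 0 °C
Reagents that add atoms: N-phenylbis(trifluoromethanesulfonimide), O=S(=O)(N(c1ccccc1)S(=O)(=O)C(F)(F)F)C(F)(F)F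
Why: C10 is quaternary, so the amide base can only remove a γ-hydrogen at C6; O-triflation of the linear dienolate gives the dienyl triflate.

Step 14
Reactants: 18 4-bromobut-1-yne
Product: 19 tert-butyl 5-bromopent-2-ynoate
Conditions: LiN(iPr)2 (1.05 equiv), THF, −78 °C; Boc2O, −78 °C; AcOH quench at −78 °C
Reagents that add atoms: di-tert-butyl dicarbonate, CC(C)(C)OC(=O)OC(=O)OC(C)(C)C
Why: acylation of the lithium acetylide with the dicarbonate gives the tert-butyl ynoate; the cold quench avoids base-induced loss of HBr.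

Step 15
Reactants: 19 ynoate
Product: 20 tert-butyl (Z)-5-bromo-3-methylpent-2-enoate
Conditions: Me2CuLi (1.2 equiv, from MeLi and CuI), THF, −78 °C; MeOH at −78 °C, then aq. NH4Cl
Reagents that add atoms: lithium dimethylcuprate, [Li+].C[Cu-]C
Why: syn-carbocupration of the ynoate with cold protonation places the chain cis to the ester, which is the 13Z geometry; the primary bromide is inert at −78 °C.

Step 16
Reactants: 17 dienyl triflate; 20 tert-butyl (Z)-5-bromo-3-methylpent-2-enoate
Product: 22 tert-butyl (4S,5R,10S,13Z)-19-[(tert-butyldimethylsilyl)oxy]labda-6,8,13-trien-15-oate, via alkylzinc bromide 21 (not isolated)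
Conditions: Zn dust, LiCl, THF, 50 °C (gives 21); then 17, Pd(OAc)2 (5 mol %), SPhos (10 mol %), THF/NMP, 60 °C
Reagents that add atoms: none
Why: Negishi coupling of a primary alkylzinc halide with an enol triflate forms C9–C11 with retention of the enoate geometry; ester and silyl ether tolerate the organozinc.

Step 17
Reactants: 22 ring B 6,8-diene
Product: 23 tert-butyl (4S,5R,9S,10R,13Z)-19-[(tert-butyldimethylsilyl)oxy]labda-7,13-dien-15-oate
Conditions: (η6-naphthalene)Cr(CO)3 (20 mol %), H2 (70 atm), THF, 45 °C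
Reagents that add atoms: none
Why: arene chromium tricarbonyl-catalysed 1,4-hydrogenation of an s-cis 1,3-diene adds both hydrogens (to C6 and C9) from the metal-bound face and leaves the 7-ene; the β face is blocked by the axial 10-methyl and 19-CH2O groups, so H-9 should enter α, and the isolated enoate is not a diene and is not reduced.

Step 18
Reactants: 23 silyl ether
Product: 24 tert-butyl (4S,5R,9S,10R,13Z)-19-hydroxylabda-7,13-dien-15-oate
Conditions: Bu4NF, THF, rt; aq. NH4Cl
Reagents that add atoms: none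
Why: fluoride-mediated desilylation; the tert-butyl ester and both alkenes are stable to fluoride.

Step 19
Reactants: 24 primary alcohol
Product: 25 tert-butyl (4S,5R,9S,10R,13Z)-19-[(Z)-2-methylbut-2-enoyloxy]labda-7,13-dien-15-oate
Conditions: LiN(SiMe3)2 (1.0 equiv), THF, −20 °C; angelic anhydride, −20 to 0 °C
Reagents that add atoms: angelic anhydride, C/C=C(/C)C(=O)OC(=O)/C(C)=C\C
Why: acylation of the preformed lithium alkoxide by the anhydride needs no nucleophilic catalyst or heat, which are the usual causes of angelate-to-tiglate isomerisation.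

Step 20
Reactants: 25 angelate tert-butyl ester
Product: 27 target, (4S,5R,9S,10R,13Z)-19-[(Z)-2-methylbut-2-enoyloxy]labda-7,13-dien-15-oic acid, via trimethylsilyl ester 26 (not isolated)
Conditions: TMSOTf, 2,6-lutidine, CH2Cl2, 0 °C; then pH 5 aqueous buffer
Reagents that add atoms: none
Why: silyl triflate-mediated cleavage of a tert-butyl ester (O-silylation, loss of the tert-butyl cation as isobutene) under buffered conditions; the primary angelate cannot fragment this way and the 7-ene sees no free strong acid.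

**Compound list**

1 | geraniol | CC(C)=CCC/C(C)=C/CO | starting material
2 | (2R,3R)-2,3-epoxygeraniol | C[C@]1(CCC=C(C)C)O[C@@H]1CO | intermediate
3 | (2R,3R)-2,3-epoxygeranyl tert-butyldimethylsilyl ether | C[C@]1(CCC=C(C)C)O[C@@H]1CO[Si](C)(C)C(C)(C)C | intermediate
4 | (R)-2-{[(tert-butyldimethylsilyl)oxy]methyl}-2,6-dimethylhept-5-enal | CC(C)=CCC[C@@](C)(C=O)CO[Si](C)(C)C(C)(C)C | intermediate
5 | methyl (2Z,4S)-4-{[(tert-butyldimethylsilyl)oxy]methyl}-4,8-dimethylnona-2,7-dienoate | COC(=O)/C=C\[C@@](C)(CO[Si](C)(C)C(C)(C)C)CCC=C(C)C | intermediate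
6 | methyl (2Z,4S)-4-(hydroxymethyl)-4,8-dimethylnona-2,7-dienoate | COC(=O)/C=C\[C@@](C)(CO)CCC=C(C)C | intermediate
7 | (5S)-5-methyl-5-(4-methylpent-3-en-1-yl)-5,6-dihydro-2H-pyran-2-one | O=C1C=C[C@](C)(CCC=C(C)C)CO1 | intermediate
8 | (2E)-2-methyl-6-[(3S)-3-methyl-6-oxo-3,6-dihydro-2H-pyran-3-yl]hex-2-enal | O=C1C=C[C@](C)(CC/C=C(\C)C=O)CO1 | intermediate
9 | (5S)-5-[(3E)-5-hydroxy-4-methylhept-3-en-1-yl]-5-methyl-5,6-dihydro-2H-pyran-2-one | O=C1C=C[C@](C)(CC/C=C(\C)C(O)CC)CO1 | intermediate
10 | (5S)-5-methyl-5-(4-methyl-5-oxoheptyl)-5,6-dihydro-2H-pyran-2-one | O=C1C=C[C@](C)(CCCC(C)C(=O)CC)CO1 | intermediate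
11 | (4aS,5S,8aS)-5,8a-dimethyl-5-propanoyloctahydro-3H-isochromen-3-one (cis-fused Michael adduct) | O=C1C[C@H]2[C@@](C)(CO1)CCC[C@]2(C)C(=O)CC | intermediate
12 | methyl 2-[(1S,2S,6S)-2-(hydroxymethyl)-2,6-dimethyl-6-propanoylcyclohexyl]acetate | COC(=O)C[C@H]1[C@@](C)(CO)CCC[C@]1(C)C(=O)CC | intermediate
13 | (4aS,5S,8aS)-5-(hydroxymethyl)-2,5,8a-trimethylhexahydronaphthalene-1,3(2H,4H)-dione | CC1C(=O)C[C@H]2[C@@](C)(CO)CCC[C@]2(C)C1=O | intermediate
14 | (4aS,5S,8aS)-5-{[(tert-butyldimethylsilyl)oxy]methyl}-2,5,8a-trimethylhexahydronaphthalene-1,3(2H,4H)-dione | CC1C(=O)C[C@H]2[C@@](C)(CO[Si](C)(C)C(C)(C)C)CCC[C@]2(C)C1=O | intermediate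
15 | (4aS,5S,8aS)-5-{[(tert-butyldimethylsilyl)oxy]methyl}-2,5,8a-trimethyl-1-oxo-1,4,4a,5,6,7,8,8a-octahydronaphthalen-3-yl trifluoromethanesulfonate | CC1=C(OS(=O)(=O)C(F)(F)F)C[C@H]2[C@@](C)(CO[Si](C)(C)C(C)(C)C)CCC[C@]2(C)C1=O | intermediate
16 | (4aS,5S,8aS)-5-{[(tert-butyldimethylsilyl)oxy]methyl}-2,5,8a-trimethyl-4a,5,6,7,8,8a-hexahydronaphthalen-1(4H)-one | CC1=CC[C@H]2[C@@](C)(CO[Si](C)(C)C(C)(C)C)CCC[C@]2(C)C1=O | intermediate
17 | (4aS,5S,8aS)-5-{[(tert-butyldimethylsilyl)oxy]methyl}-2,5,8a-trimethyl-4a,5,6,7,8,8a-hexahydronaphthalen-1-yl trifluoromethanesulfonate | CC1=C(OS(=O)(=O)C(F)(F)F)[C@@]2(C)CCC[C@](C)(CO[Si](C)(C)C(C)(C)C)[C@@H]2C=C1 | intermediate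
18 | 4-bromobut-1-yne | C#CCCBr | starting material
19 | tert-butyl 5-bromopent-2-ynoate | BrCCC#CC(=O)OC(C)(C)C | intermediate
20 | tert-butyl (Z)-5-bromo-3-methylpent-2-enoate | BrCC/C(C)=C\C(=O)OC(C)(C)C | intermediate
21 | [(Z)-5-tert-butoxy-3-methyl-5-oxopent-3-en-1-yl]zinc bromide | Br[Zn]CC/C(C)=C\C(=O)OC(C)(C)C | intermediate
22 | tert-butyl (4S,5R,10S,13Z)-19-[(tert-butyldimethylsilyl)oxy]labda-6,8,13-trien-15-oate | CC1=C(CC/C(C)=C\C(=O)OC(C)(C)C)[C@@]2(C)CCC[C@](C)(CO[Si](C)(C)C(C)(C)C)[C@@H]2C=C1 | intermediate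
23 | tert-butyl (4S,5R,9S,10R,13Z)-19-[(tert-butyldimethylsilyl)oxy]labda-7,13-dien-15-oate | CC(C)(C)[Si](C)(C)OC[C@@]1(C)CCC[C@]2(C)[C@@H](CC/C(C)=C\C(=O)OC(C)(C)C)C(C)=CC[C@@H]12 | intermediate
24 | tert-butyl (4S,5R,9S,10R,13Z)-19-hydroxylabda-7,13-dien-15-oate | OC[C@@]1(C)CCC[C@]2(C)[C@@H](CC/C(C)=C\C(=O)OC(C)(C)C)C(C)=CC[C@@H]12 | intermediate
25 | tert-butyl (4S,5R,9S,10R,13Z)-19-[(Z)-2-methylbut-2-enoyloxy]labda-7,13-dien-15-oate | C/C=C(/C)C(=O)OC[C@@]1(C)CCC[C@]2(C)[C@@H](CC/C(C)=C\C(=O)OC(C)(C)C)C(C)=CC[C@@H]12 | intermediate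
26 | trimethylsilyl (4S,5R,9S,10R,13Z)-19-[(Z)-2-methylbut-2-enoyloxy]labda-7,13-dien-15-oate | C/C=C(/C)C(=O)OC[C@@]1(C)CCC[C@]2(C)[C@@H](CC/C(C)=C\C(=O)O[Si](C)(C)C)C(C)=CC[C@@H]12 | intermediate
27 | (4S,5R,9S,10R,13Z)-19-[(Z)-2-methylbut-2-enoyloxy]labda-7,13-dien-15-oic acid | C/C=C(/C)C(=O)OC[C@@]1(C)CCC[C@]2(C)[C@@H](CC/C(C)=C\C(=O)O)C(C)=CC[C@@H]12 | target

**Step count and risks**

Total steps: 20. Longest linear sequence: 18 (steps 1–13 and 16–20; steps 14 and 15 make the side-chain fragment).

Steps most likely to fail: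

1. Step 9.
   - What may go wrong: the Michael addition joins a neopentyl acceptor carbon to a fully substituted enolate carbon and may be slow or reverse; methanolysis of the lactone before C–C bond formation would remove the relay from C4 to C5; facial selection at C10 may fail and lead to the cis-decalin.
   - Fallback (sets out from 9, comes back at 11 and from there at 13): Dess–Martin oxidation of 9 should give the E-enone F1. Conjugate hydrosilylation (Et3SiH, RhCl(PPh3)3) should then give the regiodefined tetrasubstituted triethylsilyl enol ether F2. TiCl4 in CH2Cl2 at −78 °C should close ring A by an irreversible intramolecular Mukaiyama–Michael addition on the intact lactone to give 11, now isolated. NaOMe in MeOH then takes 11 through 12 to 13.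

2. Step 17.
   - What may go wrong: the diene may not bind chromium at its tetrasubstituted terminus, or the catalyst may cause double-bond migration or over-reduction.
   - Fallback (sets out from 16, comes back at 23): Wittig methylenation of 16 (Ph3P=CH2, toluene, 90 °C) should give the exocyclic 7,9(11)-diene F3. 9-BBN should add to the methylene group from the α face to give the C11 borane F4, which NaOH/H2O2 oxidises to the primary alcohol F5 with H-9α. Dess–Martin oxidation gives the aldehyde F6 (kept cold, no base), a second Wittig methylenation the 9-vinyl compound F7, and 9-BBN the primary borane F8. B-alkyl Suzuki–Miyaura coupling (PdCl2(dppf), Cs2CO3, DMF/H2O) with the Z-iodoenoate F9, made from tert-butyl but-2-ynoate with NaI in AcOH, gives 23.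

3. Step 16.
   - What may go wrong: transmetalation and reductive elimination at C9, flanked by quaternary C10 and the 8-methyl, may be slow, so β-hydride elimination and simple reduction of the triflate compete.
   - Fallback (sets out from 17, comes back at 22): Stille coupling of 17 with tributyl(vinyl)stannane (Pd(PPh3)4, LiCl, THF, 65 °C), which is less sensitive to hindrance, should give the 9-vinyl triene F10. 9-BBN should hydroborate only the terminal vinyl group to give the borane F11. B-alkyl Suzuki–Miyaura coupling with the Z-iodoenoate F12 (made as F9) gives 22.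

**Further compounds**

F1 | step 9 | (5S)-5-methyl-5-[(3E)-4-methyl-5-oxohept-3-en-1-yl]-5,6-dihydro-2H-pyran-2-one | O=C1C=C[C@](C)(CC/C=C(\C)C(=O)CC)CO1
F2 | step 9 | (5S)-5-methyl-5-[4-methyl-5-(triethylsilyloxy)hept-4-en-1-yl]-5,6-dihydro-2H-pyran-2-one | O=C1C=C[C@](C)(CCCC(C)=C(CC)O[Si](CC)(CC)CC)CO1
F3 | step 17 | (4aR,5S,8aS)-5-{[(tert-butyldimethylsilyl)oxy]methyl}-2,5,8a-trimethyl-1-methylidene-1,4,4a,5,6,7,8,8a-octahydronaphthalene | CC1=CC[C@H]2[C@@](C)(CO[Si](C)(C)C(C)(C)C)CCC[C@]2(C)C1=C
F4 | step 17 | B-alkyl-9-BBN at C11 of the 19-silyloxy drim-7-ene core (H-9α) | CC(C)(C)[Si](C)(C)OC[C@@]1(C)CCC[C@]2(C)[C@@H](CB3C4CCCC3CCC4)C(C)=CC[C@@H]12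
F5 | step 17 | 11-hydroxy analogue (19-silyloxy drimenol type, H-9α) | CC(C)(C)[Si](C)(C)OC[C@@]1(C)CCC[C@]2(C)[C@@H](CO)C(C)=CC[C@@H]12
F6 | step 17 | 11-aldehyde (19-silyloxy drimenal type, H-9α) | CC(C)(C)[Si](C)(C)OC[C@@]1(C)CCC[C@]2(C)[C@@H](C=O)C(C)=CC[C@@H]12
F7 | step 17 | 9β-vinyl compound (C11=C12 alkene, H-9α) | CC(C)(C)[Si](C)(C)OC[C@@]1(C)CCC[C@]2(C)[C@@H](C=C)C(C)=CC[C@@H]12
F8 | step 17 | B-alkyl-9-BBN at C12 | CC(C)(C)[Si](C)(C)OC[C@@]1(C)CCC[C@]2(C)[C@@H](CCB3C4CCCC3CCC4)C(C)=CC[C@@H]12
F9 | step 17 | tert-butyl (Z)-3-iodobut-2-enoate | I/C(C)=C\C(=O)OC(C)(C)C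
F10 | step 16 | 9-vinyl ring B 6,8-diene (triene) | CC1=C(C=C)[C@@]2(C)CCC[C@](C)(CO[Si](C)(C)C(C)(C)C)[C@@H]2C=C1
F11 | step 16 | B-alkyl-9-BBN at C12 of the 6,8-diene | CC1=C(CCB3C4CCCC3CCC4)[C@@]2(C)CCC[C@](C)(CO[Si](C)(C)C(C)(C)C)[C@@H]2C=C1
F12 | step 16 | tert-butyl (Z)-3-iodobut-2-enoate | I/C(C)=C\C(=O)OC(C)(C)C
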